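The numbers in the tables are simulated on assumed constants, and the scatter is random.

The amounts you sent were two earlier runs, elm and birch, and a new flask with less second substrate than either, and you wanted a quick number.

| setting | elm | birch | flask |
|---|---|---|---|
| starting material | 0.20 M | 0.20 M | 0.20 M |
| second substrate | 0.14 M | 0.22 M | 0.100 M |
| protic impurity | 0.020 M | 0.020 M | 0.0200 M |
| precatalyst | 1.1 µM | 1.1 µM | 1.1 µM |
| remark | run made earlier | run made earlier |  |
| time |  |  | 40 h |

| run | time / h | target / % |
|---|---|---|
| elm | 5.00 | 2.6 |
| elm | 10.0 | 13.1 |
| elm | 15.0 | 27.3 |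
| elm | 20.0 | 43.4 |
| elm | 25.0 | 58.7 |
| elm | 30.0 | 68.5 |
| birch | 5.00 | 2.7 |
| birch | 10.0 | 9.4 |
| birch | 15.0 | 20.2 |
| birch | 20.0 | 32.2 |
| birch | 25.0 | 47.4 |
| birch | 30.0 | 62.3 |

(standard deviation of a reading: 1 percentage point)

- amount of target in percent of the starting material charged, at 8.0 h, 20 h and 40 h

- in percentages every species weighs as the starting material in it: one homo dimer counts as two
- on the list of suspects stand: starting material + enzyme <-> complex A; complex A -> enzyme + target; second substrate + enzyme <-> complex B; complex B -> enzyme + second product; second substrate + protic impurity -> quenched substrate; 2 starting material -> homo dimer; precatalyst <-> enzyme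

- I counted whatever had not become target as remaining starting material, divided the time by the square root of the logarithm of charged over remaining, and got 26.6 h for elm at 25.0 h; I call this the wake time.
- I chose that form to solve both ends at once: a loss first order in starting material, with a catalyst growing in proportion to time, gives target rising with the square of the time early and a falling remainder late.
- Elm at 15.0 h read 26.6 h, so the wake time read the same at these two readings of elm.
- Birch at 25.0 h read 31.2 h, longer than elm, and carried to 30.0 h this gave 60.3% against a reading of 62.3%.
- I assumed the protic impurity takes its own amount of second substrate, which left 0.120 M in elm, 0.200 M in birch and 0.0800 M in the flask.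
- Drawing the square of the wake time as a straight line in those amounts gave the flask 24.0 h, so I committed to 10.6%, 50.2% and 93.9%.
- Your forecast of 11%, 52% and 81% stood below mine at the last time, on your ground of “depletion of starting material, probably with some lost to homo dimer”.
- The flask gave 9.70%, 47.2% and 92.9%.

    starting material + enzyme ⇌ complex A (K = 3.70 L mol⁻¹, k = 3000 L mol⁻¹ s⁻¹)
    complex A → enzyme + target (k = 39.0 s⁻¹)
    second substrate + enzyme ⇌ complex B (K = 10.0 L mol⁻¹, k = 1300 L mol⁻¹ s⁻¹)
    complex B → enzyme + second product (k = 0.700 s⁻¹)
    second substrate + protic impurity → quenched substrate (k = 0.00310 L mol⁻¹ s⁻¹)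
    2 starting material → homo dimer (k = 2.00 × 10⁻⁸ L mol⁻¹ s⁻¹)
    precatalyst ⇌ enzyme (K = 3.00, k = 4.20 × 10⁻⁶ s⁻¹)

- The flask's wake time, read at 40 h, came to 24.6 h, longer than my 24.0 h and shorter than elm's 26.6 h. In the flask, precatalyst passing into enzyme had a half-life of 46 h, forward step alone, longer than the run of 40 h and longer than the 3.1 h of second substrate passing into quenched substrate with concentrations held at their charge, and at 40.0 h the protic impurity stood at 0% while precatalyst still held 56.7% of the catalyst charged.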